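**Assumption:** the stereodescriptor in the SMILES corresponds to (2S) at the flavanone C2 (O1 > aryl > C3 > H), the usual natural flavanone configuration; the route is designed for that enantiomer.

## Retrosynthetic overview

1. Target ⇐ removal of three MOM ethers from the fully protected (2S)-flavanone.
2. C2–C1' bond ⇐ Rh(I)/chiral bisphosphine 1,4-addition of a chromenyl boronic acid to a 5,7-bis(MOM)-6-prenylchromone; this joins the two halves and sets C2.
3. Chromone half ⇐ o-hydroxyaryl ynone ⇐ salicylaldehyde ⇐ 3,5-bis(MOMO)-4-prenylphenol ⇐ resorcinol (ortho-lithiation/prenylation, then Ir C–H borylation/oxidation). The A ring is decorated first and the γ-pyrone closed last, through the only free OH.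
4. Boronic acid half ⇐ 6-bromo-2,2-dimethylchromene ⇐ 7-hydroxy-2,2-dimethylchroman-4-one ⇐ resorcinol + 3,3-dimethylacrylic acid. The dimethylpyran ring is formed first and its alkene later.
5. Ring order: dimethylpyranone (B side) and γ-pyrone (A side) are built in separate branches; the γ-pyrone becomes the chiral C ring at the coupling.

## Route

### Branch A: chromone

**Step 1**
Reactants: 1, resorcinol
Product: 2, 1,3-bis(methoxymethoxy)benzene
Conditions: NaH, MOMCl, DMF, 0 °C → rt
Reagents that add atoms: chloromethyl methyl ether, COCCl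
Why: Williamson-type O-alkylation of both phenols installs MOM groups that serve as ortho-directing groups and as the final protecting groups.

**Step 2**
Reactants: 2; 3, prenyl bromide (1-bromo-3-methylbut-2-ene)
Product: 4, 1,3-bis(methoxymethoxy)-2-(3-methylbut-2-en-1-yl)benzene
Conditions: n-BuLi, TMEDA, THF, 0 °C → rt; CuI (cat.), then 3, −78 °C → rt
Reagents that add atoms: none (3 is the carbon source)
Why: Directed ortho-metalation occurs at the position flanked by both OMOM groups, and the aryl cuprate is alkylated by the allylic bromide at the primary carbon (SN2).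

**Step 3**
Reactants: 4
Product: 5, 2-[3,5-bis(methoxymethoxy)-4-(3-methylbut-2-en-1-yl)phenyl]-4,4,5,5-tetramethyl-1,3,2-dioxaborolane
Conditions: [Ir(OMe)(cod)]2 (1.5 mol%), dtbpy (3 mol%), B2pin2, THF, 60 °C
Reagents that add atoms: bis(pinacolato)diboron, CC1(C)OB(OC1(C)C)B1OC(C)(C)C(C)(C)O1
Why: Sterically controlled Ir-catalysed aromatic C–H borylation takes the only C–H with no ortho substituent (C5 of the 1,2,3-trisubstituted ring); the trisubstituted prenyl alkene is slow to react.

**Step 4**
Reactants: 5
Product: 6, 3,5-bis(methoxymethoxy)-4-(3-methylbut-2-en-1-yl)phenol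
Conditions: 30% H2O2, aq. NaOH, THF, 0 °C → rt; NH4Cl quench
Reagents that add atoms: hydrogen peroxide, OO
Why: Oxidative C–B → C–O conversion of the aryl boronate (boron-to-oxygen 1,2-shift) with alkaline peroxide, which does not epoxidise the isolated alkene.

**Step 5**
Reactants: 6; 7, paraformaldehyde
Product: 8, 6-hydroxy-2,4-bis(methoxymethoxy)-3-(3-methylbut-2-en-1-yl)benzaldehyde
Conditions: MgCl2, Et3N, (CH2O)n, MeCN, reflux
Reagents that add atoms: none (7 is the carbon source)
Why: Magnesium phenoxide-directed ortho-formylation (Casnati–Skattebøl) goes only ortho to the free OH; the two ortho sites are equivalent, so a single aldehyde forms and the free OH is now distinguished from the two MOM-protected oxygens.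

**Step 6**
Reactants: 8; 9, ethynylmagnesium bromide
Product: 10, 2-(1-hydroxyprop-2-yn-1-yl)-3,5-bis(methoxymethoxy)-4-(3-methylbut-2-en-1-yl)phenol (racemic carbinol)
Conditions: 9 (3.5 equiv), THF, 0 °C → rt; aq. NH4Cl
Reagents that add atoms: none (9 is the carbon source)
Why: Grignard 1,2-addition to the aldehyde (first equivalent consumed by the phenol); the new carbinol centre is irrelevant because it is oxidised in the next step.

**Step 7**
Reactants: 10
Product: 11, 1-[6-hydroxy-2,4-bis(methoxymethoxy)-3-(3-methylbut-2-en-1-yl)phenyl]prop-2-yn-1-one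
Conditions: activated MnO2, CH2Cl2, rt
Reagents that add atoms: none
Why: MnO2 selectively oxidises the benzylic/propargylic alcohol to the ynone without touching the prenyl alkene or MOM ethers.

**Step 8**
Reactants: 11
Product: 12, 5,7-bis(methoxymethoxy)-6-(3-methylbut-2-en-1-yl)-4H-chromen-4-one
Conditions: Et2NH, EtOH, rt, then 60 °C
Reagents that add atoms: none (Et2NH adds and is expelled)
Why: Amine conjugate addition gives a β-aminoenone that undergoes intramolecular addition–elimination by the only free phenol (formal 6-endo oxa-Michael), so only the 6-prenyl chromone can form.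

### Branch B: boronic acid

**Step 9**
Reactants: 1, resorcinol; 13, 3,3-dimethylacrylic acid (3-methylbut-2-enoic acid)
Product: 14, 7-hydroxy-2,2-dimethylchroman-4-one
Conditions: P2O5/MeSO3H (Eaton's reagent), 70 °C
Reagents that add atoms: none
Why: Friedel–Crafts acylation at C4 of resorcinol followed by intramolecular oxa-Michael closure gives the dimethylchromanone in one pot.

**Step 10**
Reactants: 14
Product: 15, 7-(methoxymethoxy)-2,2-dimethylchroman-4-one
Conditions: MOMCl, i-Pr2NEt, CH2Cl2, 0 °C → rt
Reagents that add atoms: chloromethyl methyl ether, COCCl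
Why: O-alkylation of the acidic para-acyl phenol.

**Step 11**
Reactants: 15
Product: 16, 6-bromo-7-(methoxymethoxy)-2,2-dimethylchroman-4-one
Conditions: NBS, MeCN, 0 °C → rt, dark
Reagents that add atoms: N-bromosuccinimide, O=C1CCC(=O)N1Br
Why: Electrophilic aromatic bromination goes to C6 (para to ring O, ortho to OMOM, less hindered than C8 between two oxygens); doing it at the ketone stage avoids a reactive chromene alkene.

**Step 12**
Reactants: 16
Product: 17, 6-bromo-7-(methoxymethoxy)-2,2-dimethylchroman-4-ol (racemic)
Conditions: NaBH4, MeOH/THF, 0 °C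
Reagents that add atoms: none
Why: Hydride reduction of the aryl ketone; the carbinol stereocentre is removed in the next step.

**Step 13**
Reactants: 17
Product: 18, 6-bromo-7-(methoxymethoxy)-2,2-dimethyl-2H-chromene
Conditions: MsCl, Et3N, CH2Cl2, 0 °C → rt
Reagents that add atoms: none
Why: The electron-rich benzylic mesylate ionises and eliminates in situ to the conjugated chromene under non-acidic conditions that keep the MOM ether.

**Step 14**
Reactants: 18
Product: 19, [7-(methoxymethoxy)-2,2-dimethyl-2H-chromen-6-yl]boronic acid
Conditions: n-BuLi, THF, −78 °C; B(Oi-Pr)3, −78 → 0 °C; aq. NH4Cl (pH ≈ 6)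
Reagents that add atoms: triisopropyl borate, CC(C)OB(OC(C)C)OC(C)C; water, O
Why: Fast Br–Li exchange gives an aryllithium stabilised by the ortho OMOM, which is trapped by the borate and hydrolysed to the boronic acid.

### Coupling and completion

**Step 15**
Reactants: 12; 19
Product: 20, (2S)-5,7-bis(methoxymethoxy)-2-[7-(methoxymethoxy)-2,2-dimethyl-2H-chromen-6-yl]-6-(3-methylbut-2-en-1-yl)chroman-4-one
Conditions: [Rh(OH)(cod)]2 (2.5 mol%), (S)-MeO-F12-BIPHEP (6 mol%), 19 (2.5 equiv, in portions), toluene/H2O 10:1, 50 °C, no added base
Reagents that add atoms: none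
Why: Rh-catalysed asymmetric 1,4-addition (Hayashi–Miyaura type) of the aryl-Rh species to the chromone C2, with the chiral ligand controlling the enone face to give (2S). The ligand hand is chosen by analogy with (S)-BINAP giving (S)-3-arylcyclohexanone (same face gives the same descriptor here) and must be confirmed by chiral HPLC/CD. Base-free conditions avoid retro-oxa-Michael racemisation of the product.

**Step 16**
Reactants: 20
Product: 21, (2S)-5,7-dihydroxy-2-(7-hydroxy-2,2-dimethyl-2H-chromen-6-yl)-6-(3-methylbut-2-en-1-yl)chroman-4-one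
Conditions: 3 M aq. HCl/MeOH (1:4), rt → 40 °C, monitored; NaHCO3 quench
Reagents that add atoms: none
Why: Mild acid acetal hydrolysis removes all three aryl MOM ethers; dilute acid at low temperature is chosen to leave the prenyl group, the chromene and the C2 centre intact.

## Compound list

1 | resorcinol | Oc1cccc(O)c1 | starting material
2 | 1,3-bis(methoxymethoxy)benzene | COCOc1cccc(OCOC)c1 | intermediate
3 | prenyl bromide | CC(C)=CCBr | starting material
4 | 1,3-bis(methoxymethoxy)-2-prenylbenzene | COCOc1cccc(OCOC)c1CC=C(C)C | intermediate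
5 | 3,5-bis(methoxymethoxy)-4-prenylphenylboronic acid pinacol ester | COCOc1cc(B2OC(C)(C)C(C)(C)O2)cc(OCOC)c1CC=C(C)C | intermediate
6 | 3,5-bis(methoxymethoxy)-4-prenylphenol | COCOc1cc(O)cc(OCOC)c1CC=C(C)C | intermediate
7 | paraformaldehyde (formaldehyde unit) | C=O | starting material
8 | 6-hydroxy-2,4-bis(methoxymethoxy)-3-prenylbenzaldehyde | O=Cc1c(O)cc(OCOC)c(CC=C(C)C)c1OCOC | intermediate
9 | ethynylmagnesium bromide | C#C[Mg]Br | starting material
10 | 2-(1-hydroxyprop-2-yn-1-yl)-3,5-bis(methoxymethoxy)-4-prenylphenol (racemic) | C#CC(O)c1c(O)cc(OCOC)c(CC=C(C)C)c1OCOC | intermediate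
11 | 1-[6-hydroxy-2,4-bis(methoxymethoxy)-3-prenylphenyl]prop-2-yn-1-one | C#CC(=O)c1c(O)cc(OCOC)c(CC=C(C)C)c1OCOC | intermediate
12 | 5,7-bis(methoxymethoxy)-6-prenyl-4H-chromen-4-one | COCOc1cc2occc(=O)c2c(OCOC)c1CC=C(C)C | intermediate
13 | 3,3-dimethylacrylic acid | CC(C)=CC(=O)O | starting material
14 | 7-hydroxy-2,2-dimethylchroman-4-one | CC1(C)CC(=O)c2ccc(O)cc2O1 | intermediate
15 | 7-(methoxymethoxy)-2,2-dimethylchroman-4-one | COCOc1ccc2c(c1)OC(C)(C)CC2=O | intermediate
16 | 6-bromo-7-(methoxymethoxy)-2,2-dimethylchroman-4-one | COCOc1cc2c(cc1Br)C(=O)CC(C)(C)O2 | intermediate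
17 | 6-bromo-7-(methoxymethoxy)-2,2-dimethylchroman-4-ol (racemic) | COCOc1cc2c(cc1Br)C(O)CC(C)(C)O2 | intermediate
18 | 6-bromo-7-(methoxymethoxy)-2,2-dimethyl-2H-chromene | COCOc1cc2c(cc1Br)C=CC(C)(C)O2 | intermediate
19 | [7-(methoxymethoxy)-2,2-dimethyl-2H-chromen-6-yl]boronic acid | COCOc1cc2c(cc1B(O)O)C=CC(C)(C)O2 | intermediate
20 | (2S)-tris-MOM derivative of the target | CC(C)=CCc1c(OCOC)cc2c(c1OCOC)C(=O)C[C@@H](c1cc3c(cc1OCOC)OC(C)(C)C=C3)O2 | intermediate
21 | (2S)-5,7-dihydroxy-2-(7-hydroxy-2,2-dimethyl-2H-chromen-6-yl)-6-(3-methylbut-2-en-1-yl)chroman-4-one | CC(C)=CCc1c(O)cc2c(c1O)C(=O)C[C@@H](c1cc3c(cc1O)OC(C)(C)C=C3)O2 | target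

## Summary

**Total steps:** 16 (branch A: 8; branch B: 6; coupling and deprotection: 2).

**Longest linear sequence:** 10 (steps 1–8, 15, 16).

**Steps most likely to fail, with fallbacks:**

1. **Step 15 (asymmetric Rh 1,4-addition).** The chromone is electron-rich and peri-substituted, and the ortho-alkoxy boronic acid is prone to protodeboronation, so conversion or ee may be low. Fallback: drop the conjugate addition and build C2–C3 by aldol chemistry. Convert 8 to the methyl ketone (MeMgBr, then MnO2) and 18 to the aldehyde (n-BuLi/DMF), run a Claisen–Schmidt condensation to the 2'-hydroxychalcone, then cyclise by oxa-Michael addition (chiral bifunctional cinchona-thiourea catalyst, or NaOAc followed by preparative chiral HPLC resolution).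

2. **Step 3 (Ir C–H borylation with the prenyl group present).** Competing alkene hydroboration or isomerisation could erode yield. Fallback: change the order of bond formation. Borylate/oxidise alkene-free 2 to 3,5-bis(methoxymethoxy)phenol, mask the phenol as a TIPS ether, introduce the prenyl group by lithiation between the two OMOM groups, then desilylate to 6.

3. **Step 16 (acidic removal of three MOM groups).** Acid could cyclise the prenyl group onto a neighbouring OH, attack the chromene, or racemise C2 through benzylic ionisation assisted by the 2'-oxygen. Fallback: change the protecting-group strategy before the coupling. Exchange MOM for TBS on chromone 12 (acid, then TBSCl/imidazole), carry a TBS ether through branch B from 14 (with Pd-catalysed Miyaura borylation in place of lithiation), and finish with buffered fluoride (Et3N·3HF or HF·pyridine) instead of acid.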